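The route rests on cutting the C3–C1′ bond between the chromanone (rings A and C) and aryl ring B of the dimethylchromene. The key step exploits that C3, the only stereocentre, is a tertiary carbon of ring C next to the C4 ketone: a racemic 3-bromochroman-4-one gives a planar C3 radical that a chiral nickel catalyst can arylate. One enantioconvergent Negishi coupling thus joins the two bicycles and sets (3R) from both enantiomers of the bromide. Its precursors are a silyl-protected 3-bromo-5-methoxychromanone, built from phloroglucinol, and a chromen-6-ylzinc iodide, built from 4-bromo-2-methoxyphenol by a propargyl Claisen cascade. Acid-buffered desilylation, free of base, ends the route.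

Key step: step 13

Assumption: which antipode of the pybox ligand delivers (3R) cannot be predicted reliably for a ring-locked ketone; it is fixed by a trial coupling with chiroptical assignment, and the route is written for that antipode.

Step 1
Reactants: 1 phloroglucinol; 2 3-chloropropanoic acid
Product: 3 3-chloro-1-(2,4,6-trihydroxyphenyl)propan-1-one
Conditions: CF3SO3H, 80 °C
Reagents that add atoms: none
Why: Friedel–Crafts acylation of the symmetrical, very electron-rich arene by the acid activated in CF3SO3H stops at the monoketone because the acyl group deactivates the ring, and the primary chloride is inert to the acid.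

Step 2
Reactants: 3 3-chloro-1-(2,4,6-trihydroxyphenyl)propan-1-one
Product: 4 5,7-dihydroxychroman-4-one
Conditions: 2 M aq NaOH, 0 °C to rt; then HCl to pH 2
Reagents that add atoms: none
Why: Intramolecular Williamson etherification, a 6-exo-tet attack of an ortho phenoxide on the primary chloride, closes ring C, and the two ortho hydroxyls are equivalent so only one chromanone can form.

Step 3
Reactants: 4 5,7-dihydroxychroman-4-one
Product: 6 7-(benzyloxy)-5-methoxychroman-4-one, via 7-(benzyloxy)-5-hydroxychroman-4-one 5 (not isolated)
Conditions: BnBr (1.0 equiv), K2CO3, DMF, rt; then MeI (excess), 45 °C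
Reagents that add atoms: benzyl bromide, BrCc1ccccc1; iodomethane, CI
Why: Two Williamson O-alkylations run in one pot are ordered by acidity, since the 7-hydroxyl para to the carbonyl is benzylated at room temperature by one equivalent of benzyl bromide while the hydrogen-bonded 5-hydroxyl reacts only afterwards with excess iodomethane on gentle heating.

Step 4
Reactants: 6 7-(benzyloxy)-5-methoxychroman-4-one
Product: 7 7-hydroxy-5-methoxychroman-4-one
Conditions: H2 (1 atm), Pd/C (10%), EtOAc/MeOH, rt
Reagents that add atoms: none
Why: Hydrogenolysis of the benzyl aryl ether over Pd/C is clean at this stage because no alkene or halide is present yet and the electron-rich, vinylogous-ester-like aryl ketone resists reduction at one atmosphere.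

Step 5
Reactants: 7 7-hydroxy-5-methoxychroman-4-one
Product: 8 5-methoxy-7-(triisopropylsilyloxy)chroman-4-one
Conditions: TIPSCl, imidazole, DMF, rt
Reagents that add atoms: chlorotriisopropylsilane, CC(C)[Si](Cl)(C(C)C)C(C)C
Why: Silylation of the single free phenol gives an aryl triisopropylsilyl ether that should withstand enol silylation, NBS and the organozinc coupling and that fluoride removes at the end.

Step 6
Reactants: 8 5-methoxy-7-(triisopropylsilyloxy)chroman-4-one
Product: 9 5-methoxy-7-(triisopropylsilyloxy)-4-(trimethylsilyloxy)-2H-chromene
Conditions: TMSOTf, Et3N, CH2Cl2, 0 °C; pentane, cold aq NaHCO3 wash; used crude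
Reagents that add atoms: trimethylsilyl trifluoromethanesulfonate, C[Si](C)(C)OS(=O)(=O)C(F)(F)F
Why: Soft enolisation with TMSOTf and Et3N can only give the C3–C4 enol ether because C4a bears no hydrogen, and the aryl silyl ether and methyl ether are inert.

Step 7
Reactants: 9 5-methoxy-7-(triisopropylsilyloxy)-4-(trimethylsilyloxy)-2H-chromene
Product: 10 rac-3-bromo-5-methoxy-7-(triisopropylsilyloxy)chroman-4-one
Conditions: NBS (1.05 equiv), THF, −78 °C; cold pH 7 buffer, no base; short silica plug, stored cold, used promptly
Reagents that add atoms: N-bromosuccinimide, O=C1CCC(=O)N1Br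
Why: Electrophilic bromination of a silyl enol ether by NBS at −78 °C is far faster than bromination of ring A and releases no base, so the racemic α-bromoketone should form without loss of HBr to the chromone.

Step 8
Reactants: 11 4-bromo-2-methoxyphenol; 12 3-chloro-3-methylbut-1-yne
Product: 13 4-bromo-2-methoxy-1-(2-methylbut-3-yn-2-yloxy)benzene
Conditions: CuCl2·2H2O (cat.), DBU, MeCN, 0 °C to rt
Reagents that add atoms: none
Why: Copper-catalysed O-propargylation of the phenol with the tertiary propargylic chloride and DBU is the standard entry to 1,1-dimethylpropargyl aryl ethers, and the aryl bromide is a bystander.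

Step 9
Reactants: 13 4-bromo-2-methoxy-1-(2-methylbut-3-yn-2-yloxy)benzene
Product: 16 6-bromo-8-methoxy-2,2-dimethyl-2H-chromene, via ortho-allenylphenol 14 (not isolated), via ortho-quinone methide 15 (not isolated)
Conditions: N,N-diethylaniline, 190 °C
Reagents that add atoms: none
Why: Aromatic propargyl Claisen rearrangement to the only free ortho carbon, tautomerisation to the allenylphenol, 1,5-hydrogen shift and 6-pi oxa-electrocyclisation build the 2,2-dimethylpyran ring in one thermal cascade, while rearrangement to the methoxy-bearing ortho carbon is reversible and unproductive.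

Step 10
Reactants: 16 6-bromo-8-methoxy-2,2-dimethyl-2H-chromene
Product: 17 6-bromo-2,2-dimethyl-2H-chromen-8-ol
Conditions: NaSEt (4 equiv), DMF, 120 °C; then cold 1 M HCl
Reagents that add atoms: none
Why: Ethanethiolate cleaves the aryl methyl ether by SN2 attack at the methyl carbon, a nucleophilic demethylation that should leave the chromene double bond, the tertiary allylic aryl ether and the unactivated aryl bromide untouched, unlike Lewis acids such as BBr3.

Step 11
Reactants: 17 6-bromo-2,2-dimethyl-2H-chromen-8-ol
Product: 18 6-bromo-2,2-dimethyl-8-(triisopropylsilyloxy)-2H-chromene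
Conditions: TIPSCl, imidazole, DMF, rt to 40 °C
Reagents that add atoms: chlorotriisopropylsilane, CC(C)[Si](Cl)(C(C)C)C(C)C
Why: Silylation of the phenol with TIPSCl and imidazole masks the acidic hydrogen that would quench the organometallic reagent, with a group removable together with the one on ring A.

Step 12
Reactants: 18 6-bromo-2,2-dimethyl-8-(triisopropylsilyloxy)-2H-chromene
Product: 20 [2,2-dimethyl-8-(triisopropylsilyloxy)-2H-chromen-6-yl]zinc iodide (THF solution, titrated, used directly), via chromen-6-ylmagnesium bromide 19 (not isolated)
Conditions: Mg turnings (I2-activated), THF, 45 °C; then ZnI2 (1.1 equiv), THF, 0 °C to rt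
Reagents that add atoms: zinc iodide, I[Zn]I; magnesium, [Mg] (held only in intermediate 19)
Why: Oxidative insertion of magnesium into the aryl C–Br bond followed by transmetalation with ZnI2 gives the weakly basic arylzinc iodide, and neither the aryl silyl ether nor the styrenic chromene alkene reacts with aryl Grignard or arylzinc species.

Step 13
Reactants: 10 rac-3-bromo-5-methoxy-7-(triisopropylsilyloxy)chroman-4-one; 20 [2,2-dimethyl-8-(triisopropylsilyloxy)-2H-chromen-6-yl]zinc iodide
Product: 21 (3R)-3-[2,2-dimethyl-8-(triisopropylsilyloxy)-2H-chromen-6-yl]-5-methoxy-7-(triisopropylsilyloxy)chroman-4-one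
Conditions: NiCl2(dme) (10 mol %), Ph-pybox (13 mol %, antipode per the assumption), 20 (1.3 equiv), glyme/THF, −30 °C; cold aq NH4Cl, neutral work-up
Reagents that add atoms: none
Why: Proposed new method: a monovalent arylnickel–pybox species should abstract bromine from either enantiomer of 10 to give one and the same planar C3 radical conjugated with the C4 carbonyl, which recombines with the divalent arylnickel complex formed by transmetalation from 20, and reductive elimination from the resulting trivalent nickel species forges the C3–C1′ bond. The closest known reaction type is the nickel/pybox-catalysed stereoconvergent Negishi arylation of racemic acyclic α-bromo aryl ketones with arylzinc iodides, which gives tertiary α-aryl ketones without racemisation, whereas a ring-locked 3-bromochroman-4-one with a β-aryloxy oxygen is untested as the electrophile. No ring is closed: the step only joins the chromanone (rings A and C) to the chromene bicycle. The new stereocentre C3 is set under catalyst control, the chiral pybox ligand on nickel choosing the face of the planar radical that receives the aryl group, so that both enantiomers of 10 converge on (3R). The step needs that facial selectivity together with chemoselectivity for coupling over loss of HBr to the chromone and over β-aryloxy elimination that would open ring C; the rigid s-cis aryl ketone of 10 gives the ligand two well-differentiated faces, the arylzinc is too weakly basic to eliminate HBr or enolise the product at −30 °C, and ring C holds the C2–O bond away from syn-coplanarity with a C3–Ni bond. Nucleophile 20 fits the known scope, having no ortho substituent and only a silyl ether and a styrenic alkene as bystanders.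

Step 14
Reactants: 21 (3R)-3-[2,2-dimethyl-8-(triisopropylsilyloxy)-2H-chromen-6-yl]-5-methoxy-7-(triisopropylsilyloxy)chroman-4-one
Product: 22 (3R)-7-hydroxy-3-(8-hydroxy-2,2-dimethyl-2H-chromen-6-yl)-5-methoxychroman-4-one
Conditions: Bu4NF (2.4 equiv), AcOH (3 equiv), THF, 0 °C; pH 5 buffer work-up, no amine or base
Reagents that add atoms: none
Why: Fluoride cleaves both aryl Si–O bonds while acetic acid protonates each phenoxide as it forms, so the base-labile C3–H next to the ketone never meets free fluoride, phenoxide or amine, and the chromene and the methyl ether are unaffected.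

Compound list
1 | phloroglucinol | Oc1cc(O)cc(O)c1 | starting material
2 | 3-chloropropanoic acid | OC(=O)CCCl | starting material
3 | 3-chloro-1-(2,4,6-trihydroxyphenyl)propan-1-one | O=C(CCCl)c1c(O)cc(O)cc1O | intermediate
4 | 5,7-dihydroxychroman-4-one | O=C1CCOc2cc(O)cc(O)c12 | intermediate
5 | 7-(benzyloxy)-5-hydroxychroman-4-one | O=C1CCOc2cc(OCc3ccccc3)cc(O)c12 | intermediate
6 | 7-(benzyloxy)-5-methoxychroman-4-one | COc1cc(OCc2ccccc2)cc2OCCC(=O)c12 | intermediate
7 | 7-hydroxy-5-methoxychroman-4-one | COc1cc(O)cc2OCCC(=O)c12 | intermediate
8 | 5-methoxy-7-(triisopropylsilyloxy)chroman-4-one | COc1cc(O[Si](C(C)C)(C(C)C)C(C)C)cc2OCCC(=O)c12 | intermediate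
9 | 5-methoxy-7-(triisopropylsilyloxy)-4-(trimethylsilyloxy)-2H-chromene | COc1cc(O[Si](C(C)C)(C(C)C)C(C)C)cc2OCC=C(O[Si](C)(C)C)c12 | intermediate
10 | rac-3-bromo-5-methoxy-7-(triisopropylsilyloxy)chroman-4-one (racemate) | COc1cc(O[Si](C(C)C)(C(C)C)C(C)C)cc2OCC(Br)C(=O)c12 | intermediate
11 | 4-bromo-2-methoxyphenol | COc1cc(Br)ccc1O | starting material
12 | 3-chloro-3-methylbut-1-yne | CC(C)(Cl)C#C | starting material
13 | 4-bromo-2-methoxy-1-(2-methylbut-3-yn-2-yloxy)benzene | COc1cc(Br)ccc1OC(C)(C)C#C | intermediate
14 | 4-bromo-2-methoxy-6-(3-methylbuta-1,2-dien-1-yl)phenol (ortho-allenylphenol) | COc1cc(Br)cc(C=C=C(C)C)c1O | intermediate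
15 | 4-bromo-2-methoxy-6-(3-methylbut-2-en-1-ylidene)cyclohexa-2,4-dien-1-one (ortho-quinone methide) | COC1=CC(Br)=CC(=CC=C(C)C)C1=O | intermediate
16 | 6-bromo-8-methoxy-2,2-dimethyl-2H-chromene | COc1cc(Br)cc2C=CC(C)(C)Oc12 | intermediate
17 | 6-bromo-2,2-dimethyl-2H-chromen-8-ol | Oc1cc(Br)cc2C=CC(C)(C)Oc12 | intermediate
18 | 6-bromo-2,2-dimethyl-8-(triisopropylsilyloxy)-2H-chromene | CC(C)[Si](C(C)C)(C(C)C)Oc1cc(Br)cc2C=CC(C)(C)Oc12 | intermediate
19 | [2,2-dimethyl-8-(triisopropylsilyloxy)-2H-chromen-6-yl]magnesium bromide | CC(C)[Si](C(C)C)(C(C)C)Oc1cc([Mg]Br)cc2C=CC(C)(C)Oc12 | intermediate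
20 | [2,2-dimethyl-8-(triisopropylsilyloxy)-2H-chromen-6-yl]zinc iodide | CC(C)[Si](C(C)C)(C(C)C)Oc1cc([Zn]I)cc2C=CC(C)(C)Oc12 | intermediate
21 | (3R)-3-[2,2-dimethyl-8-(triisopropylsilyloxy)-2H-chromen-6-yl]-5-methoxy-7-(triisopropylsilyloxy)chroman-4-one | COc1cc(O[Si](C(C)C)(C(C)C)C(C)C)cc2c1C(=O)[C@H](c1cc(O[Si](C(C)C)(C(C)C)C(C)C)c3c(c1)C=CC(C)(C)O3)CO2 | intermediate
22 | (3R)-7-hydroxy-3-(8-hydroxy-2,2-dimethyl-2H-chromen-6-yl)-5-methoxychroman-4-one | COc1cc(O)cc2c1C(=O)[C@H](c1cc(O)c3c(c1)C=CC(C)(C)O3)CO2 | target

Total step count: 14.
Longest linear sequence: 9 steps (steps 1 to 7, then 13 and 14); the ring B branch needs steps 8 to 12 before the coupling.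

Steps most likely to fail

1. Step 13 (the step that carries the label "Proposed new method:").
   - Process at risk: dehydrobromination of the electrophile, opening of ring C by β-aryloxy elimination at the organonickel stage, or poor facial selectivity at the ring-locked C3 radical.
   - Fallback, known chemistry, setting out from ketone 8 and aryl bromide 18 and returning at 21. Palladium-catalysed ketone α-arylation of 8 with 18 (Pd(OAc)2, XPhos, K3PO4, toluene, 80 °C) should give rac-3-[2,2-dimethyl-8-(triisopropylsilyloxy)-2H-chromen-6-yl]-5-methoxy-7-(triisopropylsilyloxy)chroman-4-one F1. Asymmetric transfer hydrogenation with dynamic kinetic resolution (RuCl(p-cymene)[(R,R)-TsDPEN], antipode to be confirmed by trial, HCO2H/Et3N, 40 °C) follows; C3 of the unreduced ketone equilibrates through its enol while one enantiomer is reduced faster. This should give the cis-alcohol (3R,4R)-3-[2,2-dimethyl-8-(triisopropylsilyloxy)-2H-chromen-6-yl]-5-methoxy-7-(triisopropylsilyloxy)chroman-4-ol F2. Oxidation of F2 with Dess–Martin periodinane in CH2Cl2 at 0 °C involves no base and should return 21 with C3 intact.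

2. Step 7.
   - Process at risk: competing bromination of the electron-rich ring A, hydrolysis of the enol ether before bromine transfer, or loss of HBr to the chromone during isolation.
   - Fallback setting out from ketone 8 and returning at 10. The enol ether is dropped and 8 is brominated directly with PhNMe3Br3 (phenyltrimethylammonium tribromide) in THF at 0 °C. This is an acid-promoted bromination of the ketone enol by a tribromide that spares activated arenes; it generates HBr and no base, so elimination is not promoted. The bromide is then crystallised cold instead of chromatographed. No new compound is made on this way (F0).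

3. Step 12.
   - Process at risk: sluggish insertion of magnesium into the electron-rich aryl bromide, with Wurtz-type homocoupling on forcing, which leaves a zinc reagent of low and uncertain titre and starves step 13.
   - Fallback setting out from aryl bromide 18 and returning at 20. Bromine–lithium exchange with n-BuLi in THF at −78 °C, in place of metal insertion, should give [2,2-dimethyl-8-(triisopropylsilyloxy)-2H-chromen-6-yl]lithium F3. Addition of ZnI2 in THF at −78 °C with warming to rt transmetalates F3 to 20. The reagent then carries lithium halide in place of the magnesium salt, and its effect on the coupling must be checked.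

Further compounds
F1 | step 13 | rac-3-[2,2-dimethyl-8-(triisopropylsilyloxy)-2H-chromen-6-yl]-5-methoxy-7-(triisopropylsilyloxy)chroman-4-one | COc1cc(O[Si](C(C)C)(C(C)C)C(C)C)cc2c1C(=O)C(c1cc(O[Si](C(C)C)(C(C)C)C(C)C)c3c(c1)C=CC(C)(C)O3)CO2
F2 | step 13 | (3R,4R)-3-[2,2-dimethyl-8-(triisopropylsilyloxy)-2H-chromen-6-yl]-5-methoxy-7-(triisopropylsilyloxy)chroman-4-ol | COc1cc(O[Si](C(C)C)(C(C)C)C(C)C)cc2c1[C@H](O)[C@H](c1cc(O[Si](C(C)C)(C(C)C)C(C)C)c3c(c1)C=CC(C)(C)O3)CO2
F0 | step 7 | none | none
F3 | step 12 | [2,2-dimethyl-8-(triisopropylsilyloxy)-2H-chromen-6-yl]lithium | [Li]c1cc(O[Si](C(C)C)(C(C)C)C(C)C)c2OC(C)(C)C=Cc2c1
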